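Primed locants denote the cyclohexene, plain ones the dihydrobenzofuran. Within ring C1'–C6' the C1'=C2' double bond is flanked by C6' and by oxygen-bearing C3', and C4' carries the second oxygen; this is the retron of a Diels–Alder reaction between a 1-acyloxy-3-substituted butadiene (C6'=C1'–C2'=C3') and a two-carbon dienophile (C4'–C5'). The precursor is thus a trans-2,3-dihydrobenzofuran bearing an (E)-4-acetoxybuta-1,3-dien-2-yl group on C2. Endo cycloaddition of acrolein, activated as a chiral iminium ion, makes C3'–C4' and C5'–C6', closes the carbocycle and fixes the cis C3'/C4' stereocentres in a single operation; the formyl group is later exchanged for hydroxyl with retention. C3 stems from rhodium-catalysed conjugate arylation, C2 from ester equilibration.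

Key step: step 10

Assumption: the face selectivities of the rhodium/(S)-BINAP aryl transfer (step 5) and of the (5S)-imidazolidinone iminium ion (step 10) follow the usual shielding models; should either sense prove opposite, the mirror-image ligand or catalyst is used with no other change.

Design remark: the target reads as (2S,3R) trans on the dihydrobenzofuran and (3'S,4'R) cis on the cyclohexene. The C2/C3 trans relationship is fixed at the ester stage, because a 2-ethynyl centre can no longer be epimerised. The diene is converged to the E isomer, because a Z-1-acyloxy diene cannot reach the s-cis geometry. TBS = tert-butyldimethylsilyl, TBSO = tert-butyldimethylsilyloxy.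

Step 1
Reactants: 1 4-(3-hydroxypropyl)-2-methoxyphenol (dihydroconiferyl alcohol)
Product: 2 2-bromo-4-(3-hydroxypropyl)-6-methoxyphenol
Conditions: NBS (1.0 equiv), MeCN, 0 °C
Reagents that add atoms: N-bromosuccinimide, O=C1CCC(=O)N1Br
Why: Electrophilic aromatic bromination, in which the free phenol directs the bromine to its only open ortho position (the para position is blocked by the side chain), should give the handle for borylation.

Step 2
Reactants: 2 2-bromo-4-(3-hydroxypropyl)-6-methoxyphenol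
Product: 3 tert-butyl{2-bromo-6-methoxy-4-[3-(TBSO)propyl]phenoxy}dimethylsilane
Conditions: TBSCl (2.5 equiv), imidazole (5 equiv), DMF, rt
Reagents that add atoms: tert-butyldimethylsilyl chloride, CC(C)(C)[Si](C)(C)Cl
Why: Standard silylation caps the phenol and the primary alcohol in one operation, and the aryl silyl ether is the one that methanolic base removes selectively in step 7.

Step 3
Reactants: 3 tert-butyl{2-bromo-6-methoxy-4-[3-(TBSO)propyl]phenoxy}dimethylsilane
Product: 4 2-{3-methoxy-2-(TBSO)-5-[3-(TBSO)propyl]phenyl}-4,4,5,5-tetramethyl-1,3,2-dioxaborolane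
Conditions: B2pin2 (1.3 equiv), PdCl2(dppf) (3 mol %), KOAc (3 equiv), 1,4-dioxane, 90 °C
Reagents that add atoms: bis(pinacolato)diboron, CC1(C)OB(OC1(C)C)B1OC(C)(C)C(C)(C)O1
Why: Miyaura borylation of the electron-rich aryl bromide under acetate conditions tolerates both silyl ethers and avoids an aryllithium that could suffer oxygen-to-carbon silyl migration.

Step 4
Reactants: 5 (tert-butyldimethylsilyloxy)acetaldehyde; 6 methyl (triphenylphosphoranylidene)acetate
Product: 7 methyl (2E)-4-(TBSO)but-2-enoate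
Conditions: CH2Cl2, rt
Reagents that add atoms: none
Why: Wittig olefination with a stabilised ylide should give the (E)-enoate selectively and delivers the future C3 carbon with its oxygen already protected.

Step 5
Reactants: 4 2-{3-methoxy-2-(TBSO)-5-[3-(TBSO)propyl]phenyl}-4,4,5,5-tetramethyl-1,3,2-dioxaborolane; 7 methyl (2E)-4-(TBSO)but-2-enoate
Product: 8 methyl (3R)-3-{3-methoxy-2-(TBSO)-5-[3-(TBSO)propyl]phenyl}-4-(TBSO)butanoate
Conditions: [RhCl(C2H4)2]2 (2.5 mol %), (S)-BINAP (6 mol %), K3PO4 (1 equiv), 1,4-dioxane/H2O (10:1), 60 °C; 7 in excess (1.5 equiv)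
Reagents that add atoms: none
Why: In this rhodium-catalysed asymmetric conjugate arylation (Hayashi–Miyaura reaction) the aryl–rhodium/(S)-BINAP species should add to the α-si face of the (E)-enoate, which sets the future C3 centre as (R).

Step 6
Reactants: 8 methyl (3R)-3-{3-methoxy-2-(TBSO)-5-[3-(TBSO)propyl]phenyl}-4-(TBSO)butanoate
Product: 10 methyl (2RS,3R)-2-bromo-3-{3-methoxy-2-(TBSO)-5-[3-(TBSO)propyl]phenyl}-4-(TBSO)butanoate, via silyl ketene acetal 9 (not isolated)
Conditions: LiN(SiMe3)2 (1.2 equiv), Me3SiCl (1.5 equiv), THF, −78 °C; then NBS (1.1 equiv), −78 → 0 °C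
Reagents that add atoms: N-bromosuccinimide, O=C1CCC(=O)N1Br (the silyl group of chlorotrimethylsilane, C[Si](C)(C)Cl, is present only in 9)
Why: α-Bromination of an ester through its silyl ketene acetal is fast at −78 °C and should outrun ring bromination, and the configuration at the brominated carbon is immaterial because C2 is corrected in step 7.

Step 7
Reactants: 10 methyl (2RS,3R)-2-bromo-3-{3-methoxy-2-(TBSO)-5-[3-(TBSO)propyl]phenyl}-4-(TBSO)butanoate
Product: 13 methyl (2S,3R)-7-methoxy-3-(TBSO-methyl)-5-[3-(TBSO)propyl]-2,3-dihydro-1-benzofuran-2-carboxylate (trans), via phenol bromo ester 11 (not isolated), via cis ester 12 (not isolated)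
Conditions: K2CO3 (2.5 equiv), MeOH, 0 °C → rt; then NaOMe (0.3 equiv), 40 °C
Reagents that add atoms: none
Why: Methanolic carbonate cleaves the aryl silyl ether selectively, the phenoxide closes the dihydrofuran by intramolecular Williamson etherification (5-exo-tet), and methoxide epimerises the α-aryloxy ester to the more stable trans isomer, so C2 is set by thermodynamics relative to C3.

Step 8
Reactants: 13 methyl (2S,3R)-7-methoxy-3-(TBSO-methyl)-5-[3-(TBSO)propyl]-2,3-dihydro-1-benzofuran-2-carboxylate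
Product: 15 (2S,3R)-2-ethynyl-7-methoxy-3-(TBSO-methyl)-5-[3-(TBSO)propyl]-2,3-dihydro-1-benzofuran, via aldehyde 14 (not isolated)
Conditions: i-Bu2AlH (1.15 equiv), CH2Cl2, −78 °C; then MeOH, K2CO3 (3 equiv), dimethyl (1-diazo-2-oxopropyl)phosphonate (1.5 equiv), −78 °C → rt
Reagents that add atoms: dimethyl (1-diazo-2-oxopropyl)phosphonate, COP(=O)(OC)C(=[N+]=[N-])C(C)=O
Why: Partial reduction of the α-alkoxy ester to the aldehyde followed in the same flask by Ohira–Bestmann (Seyferth–Gilbert) homologation should give the terminal alkyne, and the trans C2 centre is the thermodynamically preferred one and so is not endangered by the base.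

Step 9
Reactants: 15 (2S,3R)-2-ethynyl-7-methoxy-3-(TBSO-methyl)-5-[3-(TBSO)propyl]-2,3-dihydro-1-benzofuran; 16 vinyl acetate
Product: 18 (1E)-3-{(2S,3R)-7-methoxy-3-(TBSO-methyl)-5-[3-(TBSO)propyl]-2,3-dihydro-1-benzofuran-2-yl}buta-1,3-dien-1-yl acetate, via Z-dienyl acetate 17 (not isolated)
Conditions: RuCl2(=CHPh)(SIMes)(PCy3) (second-generation Grubbs catalyst, 5 mol %), vinyl acetate (10 equiv), PhMe, 60 °C; then PhSSPh (5 mol %), hν (365 nm), rt
Reagents that add atoms: none
Why: Enyne cross-metathesis of a terminal alkyne with an enol ester should give the 1-acetoxy-3-substituted diene with full atom economy, and the thiyl-radical equilibration funnels the Z portion to the E isomer, which is favoured because the Z form suffers allylic strain with the groups on C1'.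

Step 10
Reactants: 18 (1E)-3-{(2S,3R)-7-methoxy-3-(TBSO-methyl)-5-[3-(TBSO)propyl]-2,3-dihydro-1-benzofuran-2-yl}buta-1,3-dien-1-yl acetate; 19 acrolein
Product: 20 (1S,6R)-6-formyl-3-{(2S,3R)-7-methoxy-3-(TBSO-methyl)-5-[3-(TBSO)propyl]-2,3-dihydro-1-benzofuran-2-yl}cyclohex-2-en-1-yl acetate (3'S,4'R in route locants)
Conditions: (5S)-5-benzyl-2,2,3-trimethylimidazolidin-4-one hydrochloride (20 mol %), acrolein (4 equiv), MeCN/H2O (95:5), −10 °C; product used after short filtration
Reagents that add atoms: none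
Why: The secondary amine salt condenses reversibly with acrolein to an (E)-iminium ion whose lowered LUMO undergoes a concerted but asynchronous (4+2) cycloaddition with the s-cis diene of 18 (C5'–C6' bond leading), and hydrolysis of the product iminium ion releases aldehyde 20 and the catalyst. The closest known reaction type is the imidazolidinone-catalysed enantioselective Diels–Alder reaction of acrolein with 1-acyloxybutadienes and with 2-substituted butadienes. The cyclohexene is closed by intermolecular (4+2) cycloaddition, C3'–C4' and C5'–C6' both being formed suprafacially in the one event. C4' is controlled by the catalyst, whose benzyl group covers one face of the iminium ion so that the diene adds to the exposed Cα face and should give (4'R); C3' is controlled by the endo transition state together with the E geometry of the dienyl acetate, which places acetoxy and formyl cis and should give (3'S). The step needs regio-, endo and facial selectivity: the acetoxy terminus (ortho rule) and the C1' substituent (para rule) both send the formyl-bearing carbon to C4', secondary orbital overlap with the iminium π system favours endo, and the catalyst rather than the freely rotating, weakly biasing C2 centre decides the face. Any residual Z diene cannot reach the s-cis geometry and stays unchanged, and the mild acidity and low temperature should spare the silyl ethers and the enol ester.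

Step 11
Reactants: 20 (1S,6R)-6-formyl-3-{(2S,3R)-7-methoxy-3-(TBSO-methyl)-5-[3-(TBSO)propyl]-2,3-dihydro-1-benzofuran-2-yl}cyclohex-2-en-1-yl acetate
Product: 22 (1R,2S)-4-{(2S,3R)-7-methoxy-3-(TBSO-methyl)-5-[3-(TBSO)propyl]-2,3-dihydro-1-benzofuran-2-yl}cyclohex-3-ene-1,2-diol, via formate 21 (not isolated)
Conditions: mCPBA (1.2 equiv), CH2Cl2, 0 °C; Me2S quench; then K2CO3 (4 equiv), MeOH, 0 °C → rt
Reagents that add atoms: meta-chloroperbenzoic acid, OOC(=O)c1cccc(Cl)c1
Why: In this Baeyer–Villiger oxidation of an α-branched aldehyde the secondary C4' migrates with retention to give the formate, in preference to epoxidation because the C1'=C2' alkene is deactivated by its allylic acetate and allylic ether oxygens, and methanolysis of formate and acetate then frees the cis-diol without exposing the eliminable β-acetoxy aldehyde to base.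

Step 12
Reactants: 22 (1R,2S)-4-{(2S,3R)-7-methoxy-3-(TBSO-methyl)-5-[3-(TBSO)propyl]-2,3-dihydro-1-benzofuran-2-yl}cyclohex-3-ene-1,2-diol
Product: 23 (1R,2S)-4-[(2S,3R)-3-(hydroxymethyl)-5-(3-hydroxypropyl)-7-methoxy-2,3-dihydro-1-benzofuran-2-yl]cyclohex-3-ene-1,2-diol
Conditions: HF·pyridine, pyridine/THF, 0 °C → rt
Reagents that add atoms: none
Why: Buffered fluoride desilylation should remove both primary silyl ethers without ionising the allylic diol or touching any stereocentre.

Compound list
1 | 4-(3-hydroxypropyl)-2-methoxyphenol (dihydroconiferyl alcohol) | COc1cc(CCCO)ccc1O | starting material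
2 | 2-bromo-4-(3-hydroxypropyl)-6-methoxyphenol | COc1cc(CCCO)cc(Br)c1O | intermediate
3 | tert-butyl{2-bromo-6-methoxy-4-[3-(TBSO)propyl]phenoxy}dimethylsilane | COc1cc(CCCO[Si](C)(C)C(C)(C)C)cc(Br)c1O[Si](C)(C)C(C)(C)C | intermediate
4 | 2-{3-methoxy-2-(TBSO)-5-[3-(TBSO)propyl]phenyl}-4,4,5,5-tetramethyl-1,3,2-dioxaborolane | COc1cc(CCCO[Si](C)(C)C(C)(C)C)cc(B2OC(C)(C)C(C)(C)O2)c1O[Si](C)(C)C(C)(C)C | intermediate
5 | (tert-butyldimethylsilyloxy)acetaldehyde | CC(C)(C)[Si](C)(C)OCC=O | starting material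
6 | methyl (triphenylphosphoranylidene)acetate | COC(=O)C=P(c1ccccc1)(c1ccccc1)c1ccccc1 | starting material
7 | methyl (2E)-4-(TBSO)but-2-enoate | COC(=O)/C=C/CO[Si](C)(C)C(C)(C)C | intermediate
8 | methyl (3R)-3-{3-methoxy-2-(TBSO)-5-[3-(TBSO)propyl]phenyl}-4-(TBSO)butanoate | COC(=O)C[C@H](c1cc(CCCO[Si](C)(C)C(C)(C)C)cc(OC)c1O[Si](C)(C)C(C)(C)C)CO[Si](C)(C)C(C)(C)C | intermediate
9 | O-trimethylsilyl ketene acetal of 8 (3R; not isolated) | COC(O[Si](C)(C)C)=C[C@H](c1cc(CCCO[Si](C)(C)C(C)(C)C)cc(OC)c1O[Si](C)(C)C(C)(C)C)CO[Si](C)(C)C(C)(C)C | intermediate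
10 | methyl (2RS,3R)-2-bromo-3-{3-methoxy-2-(TBSO)-5-[3-(TBSO)propyl]phenyl}-4-(TBSO)butanoate | COC(=O)C(Br)[C@H](c1cc(CCCO[Si](C)(C)C(C)(C)C)cc(OC)c1O[Si](C)(C)C(C)(C)C)CO[Si](C)(C)C(C)(C)C | intermediate
11 | methyl (2RS,3R)-2-bromo-3-{2-hydroxy-3-methoxy-5-[3-(TBSO)propyl]phenyl}-4-(TBSO)butanoate (not isolated) | COC(=O)C(Br)[C@H](c1cc(CCCO[Si](C)(C)C(C)(C)C)cc(OC)c1O)CO[Si](C)(C)C(C)(C)C | intermediate
12 | methyl (2R,3R)-7-methoxy-3-(TBSO-methyl)-5-[3-(TBSO)propyl]-2,3-dihydro-1-benzofuran-2-carboxylate (cis; not isolated) | COc1cc(CCCO[Si](C)(C)C(C)(C)C)cc2c1O[C@@H](C(=O)OC)[C@H]2CO[Si](C)(C)C(C)(C)C | intermediate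
13 | methyl (2S,3R)-7-methoxy-3-(TBSO-methyl)-5-[3-(TBSO)propyl]-2,3-dihydro-1-benzofuran-2-carboxylate (trans) | COc1cc(CCCO[Si](C)(C)C(C)(C)C)cc2c1O[C@H](C(=O)OC)[C@H]2CO[Si](C)(C)C(C)(C)C | intermediate
14 | (2S,3R)-7-methoxy-3-(TBSO-methyl)-5-[3-(TBSO)propyl]-2,3-dihydro-1-benzofuran-2-carbaldehyde (not isolated) | COc1cc(CCCO[Si](C)(C)C(C)(C)C)cc2c1O[C@H](C=O)[C@H]2CO[Si](C)(C)C(C)(C)C | intermediate
15 | (2S,3R)-2-ethynyl-7-methoxy-3-(TBSO-methyl)-5-[3-(TBSO)propyl]-2,3-dihydro-1-benzofuran | COc1cc(CCCO[Si](C)(C)C(C)(C)C)cc2c1O[C@H](C#C)[C@H]2CO[Si](C)(C)C(C)(C)C | intermediate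
16 | vinyl acetate | C=COC(C)=O | starting material
17 | (1Z)-3-{(2S,3R)-7-methoxy-3-(TBSO-methyl)-5-[3-(TBSO)propyl]-2,3-dihydro-1-benzofuran-2-yl}buta-1,3-dien-1-yl acetate (not isolated) | COc1cc(CCCO[Si](C)(C)C(C)(C)C)cc2c1O[C@H](C(=C)/C=C\OC(C)=O)[C@H]2CO[Si](C)(C)C(C)(C)C | intermediate
18 | (1E)-3-{(2S,3R)-7-methoxy-3-(TBSO-methyl)-5-[3-(TBSO)propyl]-2,3-dihydro-1-benzofuran-2-yl}buta-1,3-dien-1-yl acetate | COc1cc(CCCO[Si](C)(C)C(C)(C)C)cc2c1O[C@H](C(=C)/C=C/OC(C)=O)[C@H]2CO[Si](C)(C)C(C)(C)C | intermediate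
19 | acrolein | C=CC=O | starting material
20 | (1S,6R)-6-formyl-3-{(2S,3R)-7-methoxy-3-(TBSO-methyl)-5-[3-(TBSO)propyl]-2,3-dihydro-1-benzofuran-2-yl}cyclohex-2-en-1-yl acetate | COc1cc(CCCO[Si](C)(C)C(C)(C)C)cc2c1O[C@H](C1=C[C@H](OC(C)=O)[C@H](C=O)CC1)[C@H]2CO[Si](C)(C)C(C)(C)C | intermediate
21 | (1S,6R)-6-(formyloxy)-3-{(2S,3R)-7-methoxy-3-(TBSO-methyl)-5-[3-(TBSO)propyl]-2,3-dihydro-1-benzofuran-2-yl}cyclohex-2-en-1-yl acetate (not isolated) | COc1cc(CCCO[Si](C)(C)C(C)(C)C)cc2c1O[C@H](C1=C[C@H](OC(C)=O)[C@H](OC=O)CC1)[C@H]2CO[Si](C)(C)C(C)(C)C | intermediate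
22 | (1R,2S)-4-{(2S,3R)-7-methoxy-3-(TBSO-methyl)-5-[3-(TBSO)propyl]-2,3-dihydro-1-benzofuran-2-yl}cyclohex-3-ene-1,2-diol | COc1cc(CCCO[Si](C)(C)C(C)(C)C)cc2c1O[C@H](C1=C[C@H](O)[C@H](O)CC1)[C@H]2CO[Si](C)(C)C(C)(C)C | intermediate
23 | (1R,2S)-4-[(2S,3R)-3-(hydroxymethyl)-5-(3-hydroxypropyl)-7-methoxy-2,3-dihydro-1-benzofuran-2-yl]cyclohex-3-ene-1,2-diol | COc1cc(CCCO)cc2c1O[C@H](C1=C[C@H](O)[C@H](O)CC1)[C@H]2CO | target

Total steps: 12. Longest linear sequence: 11 steps (1 → 2 → 3 → 4 → 8 → 10 → 13 → 15 → 18 → 20 → 22 → 23); step 4 is a one-step side branch.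

Steps most likely to fail

Step 10. The iminium cycloaddition may show poor facial or endo/exo discrimination with this hindered diene, or the dienyl acetate may be hydrolysed or lose its acyl group to the amine before it cycloadds. The fallback replaces catalyst control by auxiliary control under Lewis acid activation. Setting out from 18, reaction with (4S)-3-acryloyl-4-benzyl-1,3-oxazolidin-2-one (C=CC(=O)N1C(=O)OC[C@@H]1Cc1ccccc1) and Et2AlCl in CH2Cl2 at −78 °C should give the cis imide adduct F1. This is expected through the chelated s-cis acrylimide, whose benzyl group exposes the same Cα face, and an endo transition state. Reductive removal of the auxiliary with LiBH4 (Et2O, 1 equiv H2O, 0 °C) should give the primary alcohol F2. Dess–Martin oxidation (NaHCO3, CH2Cl2) comes back to the route at 20.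

Step 9. The enol ester may stall the metathesis by converting the ruthenium carbene into an unreactive acyloxy-substituted carbene, and convergence of the alkene geometry may be incomplete. The fallback separates diene construction from geometry control. Setting out from 15, enyne cross-metathesis with ethyl vinyl ether (C=COCC, same ruthenium catalyst) should give the 1-ethoxy diene F3 as a geometric mixture. Mild aqueous acid (oxalic acid, wet THF, 0 °C) hydrolyses it by terminal protonation to the (E)-enal F4. Deprotonation of the methyl group syn to the formyl group with KOt-Bu (THF, −78 °C) and O-acetylation of the potassium dienolate with acetyl chloride should give the E-dienyl acetate selectively, coming back to the route at 18.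

Step 5. Protodeboronation of the hindered, electron-rich ortho-silyloxy aryl boronate may outpace its addition to the acyclic enoate, and the aryl silyl ether may be lost in the aqueous base. The fallback uses a more reactive cyclic acceptor and a lactone detour. Setting out from 4, the same rhodium catalysis with (R)-BINAP and 2(5H)-furanone (O=C1C=CCO1) should give the (R)-aryl butyrolactone F5. Silyl ketene acetal bromination as in step 6 should give the trans bromolactone F6. K2CO3 in MeOH cleaves the aryl silyl ether, and the phenoxide displaces bromide with inversion to give the cis-fused tricyclic lactone F7. NaOMe in MeOH opens the lactone and epimerises C2 to give the trans hydroxy ester F8, which cannot relactonise. Silylation (TBSCl, imidazole, DMF) comes back to the route at 13.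

Further compounds
F1 | step 10 | (1S,6R)-6-{[(4S)-4-benzyl-2-oxo-1,3-oxazolidin-3-yl]carbonyl}-3-{(2S,3R)-7-methoxy-3-(TBSO-methyl)-5-[3-(TBSO)propyl]-2,3-dihydro-1-benzofuran-2-yl}cyclohex-2-en-1-yl acetate | COc1cc(CCCO[Si](C)(C)C(C)(C)C)cc2c1O[C@H](C1=C[C@H](OC(C)=O)[C@H](C(=O)N3C(=O)OC[C@@H]3Cc3ccccc3)CC1)[C@H]2CO[Si](C)(C)C(C)(C)C
F2 | step 10 | (1S,6S)-6-(hydroxymethyl)-3-{(2S,3R)-7-methoxy-3-(TBSO-methyl)-5-[3-(TBSO)propyl]-2,3-dihydro-1-benzofuran-2-yl}cyclohex-2-en-1-yl acetate | COc1cc(CCCO[Si](C)(C)C(C)(C)C)cc2c1O[C@H](C1=C[C@H](OC(C)=O)[C@H](CO)CC1)[C@H]2CO[Si](C)(C)C(C)(C)C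
F3 | step 9 | (2S,3R)-2-(4-ethoxybuta-1,3-dien-2-yl)-7-methoxy-3-(TBSO-methyl)-5-[3-(TBSO)propyl]-2,3-dihydro-1-benzofuran (E/Z mixture) | COc1cc(CCCO[Si](C)(C)C(C)(C)C)cc2c1O[C@H](C(=C)C=COCC)[C@H]2CO[Si](C)(C)C(C)(C)C
F4 | step 9 | (2E)-3-{(2S,3R)-7-methoxy-3-(TBSO-methyl)-5-[3-(TBSO)propyl]-2,3-dihydro-1-benzofuran-2-yl}but-2-enal | COc1cc(CCCO[Si](C)(C)C(C)(C)C)cc2c1O[C@H](/C(C)=C/C=O)[C@H]2CO[Si](C)(C)C(C)(C)C
F5 | step 5 | (4R)-4-{3-methoxy-2-(TBSO)-5-[3-(TBSO)propyl]phenyl}dihydrofuran-2(3H)-one | O=C1C[C@H](c2cc(CCCO[Si](C)(C)C(C)(C)C)cc(OC)c2O[Si](C)(C)C(C)(C)C)CO1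
F6 | step 5 | (3S,4R)-3-bromo-4-{3-methoxy-2-(TBSO)-5-[3-(TBSO)propyl]phenyl}dihydrofuran-2(3H)-one (trans) | O=C1[C@@H](Br)[C@H](c2cc(CCCO[Si](C)(C)C(C)(C)C)cc(OC)c2O[Si](C)(C)C(C)(C)C)CO1
F7 | step 5 | (3aR,8bR)-5-methoxy-7-[3-(TBSO)propyl]-3a,8b-dihydro-1H-furo[3,4-b][1]benzofuran-3-one (cis-fused tricyclic lactone) | O=C1OC[C@H]2c3cc(CCCO[Si](C)(C)C(C)(C)C)cc(OC)c3O[C@@H]12
F8 | step 5 | methyl (2S,3R)-3-(hydroxymethyl)-7-methoxy-5-[3-(TBSO)propyl]-2,3-dihydro-1-benzofuran-2-carboxylate | COc1cc(CCCO[Si](C)(C)C(C)(C)C)cc2c1O[C@H](C(=O)OC)[C@H]2CO
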